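**Plan**

- Numbering: cyclobutane C1 and C2 carry the two (R)-danshensu esters; C3 (next to C2) and C4 (next to C1) carry the catechols. Cuts, in order: ten O–benzyl bonds and two aryl C–H bonds (from aryl triflates); the C1 ester C–O bond (lactone opened by a danshensu alkoxide); the C1–carbonyl bond (CO); C1–C4 and C2–C3 ([2+2] of a stilbene with a danshensu propiolate); the stilbene C=C (McMurry).
- Forward: stilbene, then the four-membered ring (step 6), then a six-membered lactone cis-fused to it (step 8), then opening of that lactone by the second danshensu unit, removal of the two tether oxygens, and hydrogenolysis.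
- Enabling feature: the C1 carboxyl is cis to the C4 aryl and trans to the C2 ester. An ortho hydroxyl on the C4 aryl can therefore capture an acyl group at C1 of a C1=C2 cyclobutene ester in a six-membered lactone cis-fused to the ring, while hydrogen enters C2 from the same face.
- Stereochemistry: both side-chain centres come from (R)-danshensu. C3/C4 are trans from the E-stilbene, and their absolute sense is secured by separating diastereomers after step 8. C1 and C2 are set in step 8 by the tether and the syn addition.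
- Design constraint: a cyclobutene with trans aryl groups on both saturated carbons is expected to open conrotatorily to a 1,3-diene near room temperature. Compounds 9 and 10 are therefore kept cold, and the carbonylation is run at 0–10 °C with a palladium hydride of a type known to turn over in the cold.

Key step: step 8

Assumption: because 9 and 10 are thermally labile, the diastereomers from step 6 are not separated at the cyclobutene stage; the (3R,4R) series is carried along and removed as its lactone (ring centres 1S,2S,3S,4S) after step 8, where the configuration is also assigned.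

**Route**

Step 1
Reactants: 1 (R)-danshensu [(R)-3-(3,4-dihydroxyphenyl)-2-hydroxypropanoic acid]
Product: 2 benzyl (R)-3-[3,4-bis(benzyloxy)phenyl]-2-hydroxypropanoate
Conditions: BnBr (3.3 equiv), K2CO3, DMF, rt, argon
Reagents that add atoms: benzyl bromide, BrCc1ccccc1
Why: Williamson O-alkylation takes the two phenoxides and the carboxylate that K2CO3 generates, while the secondary alcohol stays protonated and the stereocentre is untouched.

Step 2
Reactants: 2 benzyl (R)-3-[3,4-bis(benzyloxy)phenyl]-2-hydroxypropanoate; 3 propiolic acid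
Product: 4 benzyl (R)-3-[3,4-bis(benzyloxy)phenyl]-2-(prop-2-ynoyloxy)propanoate
Conditions: DCC, DMAP (5 mol%), CH2Cl2, −20 → 0 °C
Reagents that add atoms: none
Why: Steglich esterification acylates the hydroxyl without breaking a bond to the stereocentre, and low temperature with little DMAP limits amine addition to the ynoate.

Step 3
Reactants: 5 2,4,5-trihydroxybenzaldehyde
Product: 6 4,5-bis(benzyloxy)-2-hydroxybenzaldehyde
Conditions: BnBr (2.05 equiv), K2CO3 (2.1 equiv), DMF, 0 °C → rt, argon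
Reagents that add atoms: benzyl bromide, BrCc1ccccc1
Why: Williamson alkylation should take the 4- and 5-phenoxides, because the 2-hydroxyl is hydrogen-bonded to the aldehyde and its phenoxide is the least nucleophilic.

Step 4
Reactants: 6 4,5-bis(benzyloxy)-2-hydroxybenzaldehyde
Product: 7 4,5-bis(benzyloxy)-2-[(tert-butyldimethylsilyl)oxy]benzaldehyde
Conditions: TBSCl, imidazole, DMF, rt
Reagents that add atoms: tert-butyldimethylsilyl chloride, CC(C)(C)[Si](C)(C)Cl
Why: imidazole-promoted silylation of the phenol masks the tether oxygen through the titanium and aluminium steps and can be reversed with fluoride in the cold.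

Step 5
Reactants: 7 4,5-bis(benzyloxy)-2-[(tert-butyldimethylsilyl)oxy]benzaldehyde (two molecules)
Product: 8 (E)-1,2-bis{4,5-bis(benzyloxy)-2-[(tert-butyldimethylsilyl)oxy]phenyl}ethene
Conditions: TiCl4, Zn, pyridine, THF, reflux
Reagents that add atoms: none
Why: McMurry reductive coupling of an aryl aldehyde on low-valent titanium gives the symmetric stilbene, with the E isomer favoured for two ortho-substituted aryl groups.

Step 6
Reactants: 8 (E)-1,2-bis{4,5-bis(benzyloxy)-2-[(tert-butyldimethylsilyl)oxy]phenyl}ethene; 4 benzyl (R)-3-[3,4-bis(benzyloxy)phenyl]-2-(prop-2-ynoyloxy)propanoate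
Product: 9 (R)-1-(benzyloxy)-3-[3,4-bis(benzyloxy)phenyl]-1-oxopropan-2-yl (3S,4S)-3,4-bis{4,5-bis(benzyloxy)-2-[(tert-butyldimethylsilyl)oxy]phenyl}cyclobut-1-ene-1-carboxylate
Conditions: EtAlCl2 (2.5 equiv), CH2Cl2, −78 °C; MeOH/Et3N, then aqueous potassium sodium tartrate at ≤ 0 °C; solution kept at ≤ −20 °C and used crude
Reagents that add atoms: none
Why: this is a Lewis-acid-promoted [2+2] cycloaddition of a propiolate ester with a 1,2-disubstituted alkene, stepwise here (the stilbene attacks the alkyne terminus and the benzylic cation is closed by the aluminium allenolate), so the E-stilbene should give the trans-3,4-diaryl cyclobutene, without useful facial bias, as 9 together with its (3R,4R) diastereomer.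

Step 7
Reactants: 9 (3S,4S)-cyclobutene bis(silyl ether) from step 6
Product: 10 (R)-1-(benzyloxy)-3-[3,4-bis(benzyloxy)phenyl]-1-oxopropan-2-yl (3S,4S)-3,4-bis[4,5-bis(benzyloxy)-2-hydroxyphenyl]cyclobut-1-ene-1-carboxylate
Conditions: Bu4NF, AcOH (1:1.2), THF, −30 °C; cold work-up, used at once
Reagents that add atoms: none
Why: fluoride desilylation of the two aryl silyl ethers is buffered with acetic acid so that no phenoxide is free for oxa-Michael addition to the enoate, and is run cold so that the cyclobutene does not open.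

Step 8
Reactants: 10 (3S,4S)-cyclobutene bis-phenol from step 7
Product: 11 (R)-1-(benzyloxy)-3-[3,4-bis(benzyloxy)phenyl]-1-oxopropan-2-yl (1R,2R,2aR,8bR)-6,7-bis(benzyloxy)-1-[4,5-bis(benzyloxy)-2-hydroxyphenyl]-3-oxo-1,2,2a,8b-tetrahydro-3H-cyclobuta[c]chromene-2-carboxylate (cyclobutane cis-fused to a dihydrocoumarin; in target numbering C1 carries the lactone carbonyl, C2 the danshensu ester, C3 the free-phenol aryl, C4 the aryl bearing the lactone oxygen, all four centres R)
Conditions: Pd2(dba)3 (5 mol%), 1,2-bis(di-tert-butylphosphinomethyl)benzene (dtbpx, 12 mol%), MsOH (25 mol%), CO (10 bar), CH2Cl2, 0 → 10 °C; chromatography to remove the (1S,2S,3S,4S)-ring lactone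
Reagents that add atoms: carbon monoxide, [C-]#[O+]
Why: Proposed new method: the cationic hydride [(dtbpx)Pd(H)]+ (from zerovalent palladium and MsOH) should add syn and reversibly across the strained C1=C2 bond with hydrogen at the ester-bearing C2 and palladium at C1, CO inserts into the C1–Pd bond with retention, and the ortho hydroxyl of the C4 aryl attacks the acylpalladium, releasing the lactone and regenerating the hydride. The closest known reaction is the palladium-catalysed cyclocarbonylation of 2-allylphenols to benzo-fused lactones, moved here to the β-carbon of a cyclobutene enoate and to a diphosphine whose hydride cycle runs below room temperature, which is required because 10 would open to the diene on heating. The six-membered lactone closes by intramolecular O-acylation (6-exo-trig at the acyl carbon) and can only be cis-fused to the four-membered ring, so the C1 carbonyl ends on the face of the C4 aryl (C1 is set by the C4 centre through the tether). Because hydrogen and acyl arrive on the same face, the C2 ester is left trans to the new carbonyl and cis to the C3 aryl (C2 is set by the syn addition). The step needs acyl at C1 rather than C2 and attack on the C4-aryl face: palladium at C2 would be a tertiary enolate that inserts CO poorly and reverts, the adduct on the other face cannot lactonise and reverts by β-hydride elimination, and the absence of base and of H2 suppresses oxa-Michael addition and alkene reduction.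

Step 9
Reactants: 11 lactone from step 8; 2 benzyl (R)-3-[3,4-bis(benzyloxy)phenyl]-2-hydroxypropanoate
Product: 13 bis[(R)-1-(benzyloxy)-3-[3,4-bis(benzyloxy)phenyl]-1-oxopropan-2-yl] (1R,2R,3R,4R)-3,4-bis{4,5-bis(benzyloxy)-2-[(trifluoromethanesulfonyl)oxy]phenyl}cyclobutane-1,2-dicarboxylate, via dilithium bis-phenoxide diester 12 (not isolated)
Conditions: 2 (1.2 equiv), LiN(SiMe3)2 (2.2 equiv), THF, −78 → −20 °C; then PhNTf2 (2.4 equiv), −20 °C → rt; aqueous NH4Cl
Reagents that add atoms: N-phenylbis(trifluoromethanesulfonimide), O=S(=O)(N(c1ccccc1)S(=O)(=O)C(F)(F)F)C(F)(F)F; lithium bis(trimethylsilyl)amide, [Li+].C[Si](C)(C)[N-][Si](C)(C)C (supplies the lithium of 12 only)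
Why: the lithium alkoxide of 2 opens the aryl ester of the lactone by acyl substitution (transesterification driven by release of the more stable phenoxide) without touching C1 or C2, and both phenoxides are trapped at once as aryl triflates, which forestalls re-lactonisation.

Step 10
Reactants: 13 bis-triflate from step 9
Product: 14 bis[(R)-1-(benzyloxy)-3-[3,4-bis(benzyloxy)phenyl]-1-oxopropan-2-yl] (1R,2R,3R,4R)-3,4-bis[3,4-bis(benzyloxy)phenyl]cyclobutane-1,2-dicarboxylate
Conditions: Pd(OAc)2 (10 mol%), 1,1'-bis(diphenylphosphino)ferrocene (dppf, 12 mol%), HCO2H, Et3N, DMF, 70 °C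
Reagents that add atoms: none
Why: palladium-catalysed reduction of aryl triflates with formate as hydride donor (oxidative addition, decarboxylation of formate, C–H reductive elimination) removes both tether oxygens and leaves benzyl ethers, benzyl esters and all stereocentres alone.

Step 11
Reactants: 14 perbenzylated diester from step 10
Product: 15 (2R,2'R)-2,2'-{[(1R,2R,3R,4R)-3,4-bis(3,4-dihydroxyphenyl)cyclobutane-1,2-dicarbonyl]bis(oxy)}bis[3-(3,4-dihydroxyphenyl)propanoic acid] (CNP0163929.1)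
Conditions: H2 (1 atm), 10% Pd/C, THF/EtOAc, rt; filtration under argon
Reagents that add atoms: none
Why: catalytic hydrogenolysis cleaves the eight benzyl ethers and two benzyl esters, whereas the secondary alkyl ester linkages and the cyclobutane are not hydrogenolysed under these conditions.

**Compound list**

1 | (R)-danshensu | O[C@H](Cc1ccc(O)c(O)c1)C(=O)O | starting material
2 | benzyl (R)-3-[3,4-bis(benzyloxy)phenyl]-2-hydroxypropanoate | O[C@H](Cc1ccc(OCc2ccccc2)c(OCc2ccccc2)c1)C(=O)OCc1ccccc1 | intermediate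
3 | propiolic acid | C#CC(=O)O | starting material
4 | benzyl (R)-3-[3,4-bis(benzyloxy)phenyl]-2-(prop-2-ynoyloxy)propanoate | C#CC(=O)O[C@H](Cc1ccc(OCc2ccccc2)c(OCc2ccccc2)c1)C(=O)OCc1ccccc1 | intermediate
5 | 2,4,5-trihydroxybenzaldehyde | O=Cc1cc(O)c(O)cc1O | starting material
6 | 4,5-bis(benzyloxy)-2-hydroxybenzaldehyde | O=Cc1cc(OCc2ccccc2)c(OCc2ccccc2)cc1O | intermediate
7 | 4,5-bis(benzyloxy)-2-[(tert-butyldimethylsilyl)oxy]benzaldehyde | O=Cc1cc(OCc2ccccc2)c(OCc2ccccc2)cc1O[Si](C)(C)C(C)(C)C | intermediate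
8 | (E)-1,2-bis{4,5-bis(benzyloxy)-2-[(tert-butyldimethylsilyl)oxy]phenyl}ethene | CC(C)(C)[Si](C)(C)Oc1cc(OCc2ccccc2)c(OCc2ccccc2)cc1/C=C/c1cc(OCc2ccccc2)c(OCc2ccccc2)cc1O[Si](C)(C)C(C)(C)C | intermediate
9 | (R)-1-(benzyloxy)-3-[3,4-bis(benzyloxy)phenyl]-1-oxopropan-2-yl (3S,4S)-3,4-bis{4,5-bis(benzyloxy)-2-[(tert-butyldimethylsilyl)oxy]phenyl}cyclobut-1-ene-1-carboxylate | O=C(O[C@H](Cc1ccc(OCc2ccccc2)c(OCc2ccccc2)c1)C(=O)OCc1ccccc1)C1=C[C@H](c2cc(OCc3ccccc3)c(OCc3ccccc3)cc2O[Si](C)(C)C(C)(C)C)[C@H]1c1cc(OCc2ccccc2)c(OCc2ccccc2)cc1O[Si](C)(C)C(C)(C)C | intermediate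
10 | (R)-1-(benzyloxy)-3-[3,4-bis(benzyloxy)phenyl]-1-oxopropan-2-yl (3S,4S)-3,4-bis[4,5-bis(benzyloxy)-2-hydroxyphenyl]cyclobut-1-ene-1-carboxylate | O=C(O[C@H](Cc1ccc(OCc2ccccc2)c(OCc2ccccc2)c1)C(=O)OCc1ccccc1)C1=C[C@H](c2cc(OCc3ccccc3)c(OCc3ccccc3)cc2O)[C@H]1c1cc(OCc2ccccc2)c(OCc2ccccc2)cc1O | intermediate
11 | (R)-1-(benzyloxy)-3-[3,4-bis(benzyloxy)phenyl]-1-oxopropan-2-yl (1R,2R,2aR,8bR)-6,7-bis(benzyloxy)-1-[4,5-bis(benzyloxy)-2-hydroxyphenyl]-3-oxo-1,2,2a,8b-tetrahydro-3H-cyclobuta[c]chromene-2-carboxylate | O=C2[C@H]1[C@H](C(=O)O[C@H](Cc3ccc(OCc4ccccc4)c(OCc4ccccc4)c3)C(=O)OCc3ccccc3)[C@H](c3cc(OCc4ccccc4)c(OCc4ccccc4)cc3O)[C@H]1c1cc(OCc3ccccc3)c(OCc3ccccc3)cc1O2 | intermediate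
12 | dilithium salt of bis[(R)-1-(benzyloxy)-3-[3,4-bis(benzyloxy)phenyl]-1-oxopropan-2-yl] (1R,2R,3R,4R)-3,4-bis[4,5-bis(benzyloxy)-2-oxidophenyl]cyclobutane-1,2-dicarboxylate | [Li+].[Li+].O=C(O[C@H](Cc1ccc(OCc2ccccc2)c(OCc2ccccc2)c1)C(=O)OCc1ccccc1)[C@H]1[C@H](C(=O)O[C@H](Cc2ccc(OCc3ccccc3)c(OCc3ccccc3)c2)C(=O)OCc2ccccc2)[C@H](c2cc(OCc3ccccc3)c(OCc3ccccc3)cc2[O-])[C@H]1c1cc(OCc2ccccc2)c(OCc2ccccc2)cc1[O-] | intermediate (not isolated)
13 | bis[(R)-1-(benzyloxy)-3-[3,4-bis(benzyloxy)phenyl]-1-oxopropan-2-yl] (1R,2R,3R,4R)-3,4-bis{4,5-bis(benzyloxy)-2-[(trifluoromethanesulfonyl)oxy]phenyl}cyclobutane-1,2-dicarboxylate | O=C(O[C@H](Cc1ccc(OCc2ccccc2)c(OCc2ccccc2)c1)C(=O)OCc1ccccc1)[C@H]1[C@H](C(=O)O[C@H](Cc2ccc(OCc3ccccc3)c(OCc3ccccc3)c2)C(=O)OCc2ccccc2)[C@H](c2cc(OCc3ccccc3)c(OCc3ccccc3)cc2OS(=O)(=O)C(F)(F)F)[C@H]1c1cc(OCc2ccccc2)c(OCc2ccccc2)cc1OS(=O)(=O)C(F)(F)F | intermediate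
14 | bis[(R)-1-(benzyloxy)-3-[3,4-bis(benzyloxy)phenyl]-1-oxopropan-2-yl] (1R,2R,3R,4R)-3,4-bis[3,4-bis(benzyloxy)phenyl]cyclobutane-1,2-dicarboxylate | O=C(O[C@H](Cc1ccc(OCc2ccccc2)c(OCc2ccccc2)c1)C(=O)OCc1ccccc1)[C@H]1[C@H](C(=O)O[C@H](Cc2ccc(OCc3ccccc3)c(OCc3ccccc3)c2)C(=O)OCc2ccccc2)[C@H](c2ccc(OCc3ccccc3)c(OCc3ccccc3)c2)[C@H]1c1ccc(OCc2ccccc2)c(OCc2ccccc2)c1 | intermediate
15 | (2R,2'R)-2,2'-{[(1R,2R,3R,4R)-3,4-bis(3,4-dihydroxyphenyl)cyclobutane-1,2-dicarbonyl]bis(oxy)}bis[3-(3,4-dihydroxyphenyl)propanoic acid] | O=C(O[C@H](Cc1ccc(O)c(O)c1)C(=O)O)[C@H]1[C@H](C(=O)O[C@H](Cc2ccc(O)c(O)c2)C(=O)O)[C@H](c2ccc(O)c(O)c2)[C@H]1c1ccc(O)c(O)c1 | target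

**Step count**

Total steps: 11. Longest linear sequence: 9 steps (5 → 15, steps 3–11); the side branch 1 → 2 → 4 is 2 steps, and 2 is used again in step 9.

**Steps most likely to fail**

1. Step 8 (Proposed new method). Conrotatory ring opening of 10 may outrun a slow cold hydropalladation. The C4-aryl hydroxyl may add to C1 (oxa-Michael). Insertion on the face away from the C4 aryl may end in intermolecular acyl transfer instead of reverting. Fallback with known chemistry, from 6 back to 13: aldehyde 6 is heated with ethyl (triphenylphosphoranylidene)acetate in N,N-diethylaniline (Wittig olefination); the ethyl (E)-3-[4,5-bis(benzyloxy)-2-hydroxyphenyl]prop-2-enoate F1 formed in the flask isomerises and lactonises to 6,7-bis(benzyloxy)coumarin F2. Benzophenone-sensitised irradiation (benzene, λ > 340 nm) should give the racemic anti head-to-head cyclobutane dimer F3 by triplet [2+2] photodimerisation. Both lactones of F3 are then opened with 2 (2.2 equiv) and LiN(SiMe3)2, and the phenoxides are triflated in the same flask with PhNTf2. This gives 12 together with its ring diastereomer F4, and from them 13 and the diastereomeric bis-triflate F5; chromatography removes F5 and the route continues from 13.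

2. Step 6. The Lewis acid may cleave benzyl or silyl ethers. The activated ynoate may attack the electron-rich rings (Friedel–Crafts). The zwitterion may collapse to open-chain products, or the cyclobutene may open while still complexed to aluminium. Fallback, from 8 back to 9: stilbene 8 is treated with dichloroketene (Cl3CCOCl, Zn, Et2O) to give the racemic trans-dichlorocyclobutanone F6 by ketene [2+2] cycloaddition. Zn/AcOH dechlorination gives the cyclobutanone F7. Kinetic deprotonation at the methylene with LiN(SiMe3)2 and trapping with PhNTf2 at −78 °C gives the cyclobutenyl triflate F8, handled cold. Palladium-catalysed alkoxycarbonylation with 2 (Pd(OAc)2, PPh3, CO 1 atm, Et3N, DMF, 0–10 °C) then gives 9 with its (3R,4R) diastereomer, as in the main route.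

3. Step 9. Lactone opening may be incomplete or reversible (a phenoxide re-closing on either ester with loss of alkoxide). The alkoxide may exchange at the benzyl esters. Base may epimerise C1 or C2. The hindered lithium phenoxides may triflate slowly. Fallback, from 11 back to 14: 11 is opened with lithium allyloxide (allyl alcohol, LiN(SiMe3)2, THF, −78 → −20 °C), and the dilithium bis-phenoxide allyl ester F9 is triflated in the flask with PhNTf2 to the allyl ester bis-triflate F10. Pd(OAc)2/dppf with HCO2H/Et3N then reduces both triflates and cleaves the allyl ester, giving the monoacid F11. Esterification of F11 with 2 (EDC·HCl, DMAP, CH2Cl2, 0 °C) installs the second danshensu unit after the phenols are gone and gives 14.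

**Further compounds**

F1 | step 8 | ethyl (E)-3-[4,5-bis(benzyloxy)-2-hydroxyphenyl]prop-2-enoate | CCOC(=O)/C=C/c1cc(OCc2ccccc2)c(OCc2ccccc2)cc1O
F2 | step 8 | 6,7-bis(benzyloxy)-2H-chromen-2-one | O=C1C=Cc2cc(OCc3ccccc3)c(OCc3ccccc3)cc2O1
F3 | step 8 | racemic anti head-to-head cyclobutane dimer of F2 (bis-lactone; the enantiomer drawn leads to 13) | O=C2[C@H]1[C@H](C(=O)O3)[C@H](c4cc(OCc5ccccc5)c(OCc5ccccc5)cc43)[C@H]1c1cc(OCc3ccccc3)c(OCc3ccccc3)cc1O2
F4 | step 8 | diastereomer of 12 with ring centres 1S,2S,3S,4S (dilithium salt) | [Li+].[Li+].O=C(O[C@H](Cc1ccc(OCc2ccccc2)c(OCc2ccccc2)c1)C(=O)OCc1ccccc1)[C@@H]1[C@@H](C(=O)O[C@H](Cc2ccc(OCc3ccccc3)c(OCc3ccccc3)c2)C(=O)OCc2ccccc2)[C@@H](c2cc(OCc3ccccc3)c(OCc3ccccc3)cc2[O-])[C@@H]1c1cc(OCc2ccccc2)c(OCc2ccccc2)cc1[O-]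
F5 | step 8 | diastereomer of 13 with ring centres 1S,2S,3S,4S | O=C(O[C@H](Cc1ccc(OCc2ccccc2)c(OCc2ccccc2)c1)C(=O)OCc1ccccc1)[C@@H]1[C@@H](C(=O)O[C@H](Cc2ccc(OCc3ccccc3)c(OCc3ccccc3)c2)C(=O)OCc2ccccc2)[C@@H](c2cc(OCc3ccccc3)c(OCc3ccccc3)cc2OS(=O)(=O)C(F)(F)F)[C@@H]1c1cc(OCc2ccccc2)c(OCc2ccccc2)cc1OS(=O)(=O)C(F)(F)F
F6 | step 6 | racemic trans-2,2-dichloro-3,4-bis{4,5-bis(benzyloxy)-2-[(tert-butyldimethylsilyl)oxy]phenyl}cyclobutan-1-one (one enantiomer drawn) | O=C1C(Cl)(Cl)[C@H](c2cc(OCc3ccccc3)c(OCc3ccccc3)cc2O[Si](C)(C)C(C)(C)C)[C@H]1c1cc(OCc2ccccc2)c(OCc2ccccc2)cc1O[Si](C)(C)C(C)(C)C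
F7 | step 6 | racemic trans-2,3-bis{4,5-bis(benzyloxy)-2-[(tert-butyldimethylsilyl)oxy]phenyl}cyclobutan-1-one (one enantiomer drawn) | O=C1C[C@H](c2cc(OCc3ccccc3)c(OCc3ccccc3)cc2O[Si](C)(C)C(C)(C)C)[C@H]1c1cc(OCc2ccccc2)c(OCc2ccccc2)cc1O[Si](C)(C)C(C)(C)C
F8 | step 6 | racemic trans-3,4-bis{4,5-bis(benzyloxy)-2-[(tert-butyldimethylsilyl)oxy]phenyl}cyclobut-1-en-1-yl trifluoromethanesulfonate (one enantiomer drawn) | O=S(=O)(OC1=C[C@H](c2cc(OCc3ccccc3)c(OCc3ccccc3)cc2O[Si](C)(C)C(C)(C)C)[C@H]1c1cc(OCc2ccccc2)c(OCc2ccccc2)cc1O[Si](C)(C)C(C)(C)C)C(F)(F)F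
F9 | step 9 | dilithium salt of 1-allyl 2-[(R)-1-(benzyloxy)-3-[3,4-bis(benzyloxy)phenyl]-1-oxopropan-2-yl] (1R,2R,3R,4R)-3,4-bis[4,5-bis(benzyloxy)-2-oxidophenyl]cyclobutane-1,2-dicarboxylate | [Li+].[Li+].C=CCOC(=O)[C@H]1[C@H](C(=O)O[C@H](Cc2ccc(OCc3ccccc3)c(OCc3ccccc3)c2)C(=O)OCc2ccccc2)[C@H](c2cc(OCc3ccccc3)c(OCc3ccccc3)cc2[O-])[C@H]1c1cc(OCc2ccccc2)c(OCc2ccccc2)cc1[O-]
F10 | step 9 | 1-allyl 2-[(R)-1-(benzyloxy)-3-[3,4-bis(benzyloxy)phenyl]-1-oxopropan-2-yl] (1R,2R,3R,4R)-3,4-bis{4,5-bis(benzyloxy)-2-[(trifluoromethanesulfonyl)oxy]phenyl}cyclobutane-1,2-dicarboxylate | C=CCOC(=O)[C@H]1[C@H](C(=O)O[C@H](Cc2ccc(OCc3ccccc3)c(OCc3ccccc3)c2)C(=O)OCc2ccccc2)[C@H](c2cc(OCc3ccccc3)c(OCc3ccccc3)cc2OS(=O)(=O)C(F)(F)F)[C@H]1c1cc(OCc2ccccc2)c(OCc2ccccc2)cc1OS(=O)(=O)C(F)(F)F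
F11 | step 9 | (1R,2R,3R,4R)-2-{[(R)-1-(benzyloxy)-3-[3,4-bis(benzyloxy)phenyl]-1-oxopropan-2-yl]oxycarbonyl}-3,4-bis[3,4-bis(benzyloxy)phenyl]cyclobutane-1-carboxylic acid | OC(=O)[C@H]1[C@H](C(=O)O[C@H](Cc2ccc(OCc3ccccc3)c(OCc3ccccc3)c2)C(=O)OCc2ccccc2)[C@H](c2ccc(OCc3ccccc3)c(OCc3ccccc3)c2)[C@H]1c1ccc(OCc2ccccc2)c(OCc2ccccc2)c1
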